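(The constants used here are assumed, and the outcome is calculated.)

Count G against the exposure of the flask to X, not against the clock.

    X ⇌ E (K1 = 1.0, k1 = 1.42 min⁻¹, Ea1 = 79.0 kJ mol⁻¹, ΔH1 = 14.0 kJ mol⁻¹)
    X → G (k2 = 0.0113 min⁻¹, Ea2 = 91.0 kJ mol⁻¹)
    E → J (k3 = 0.0195 min⁻¹, Ea3 = 87.0 kJ mol⁻¹)
    X + G → X.G (k4 = 3.20 M⁻¹ min⁻¹, Ea4 = 60.0 kJ mol⁻¹)
    (constants at 25 °C)

in all of them: X 0.050 M; time 50 min

| run | temperature |
|---|---|
| ochre | 25 °C |
| grey | 50 °C |

* the flask with the highest amount of G, in percent of the X charged ("all alike" if they lie within 1.5 percentage points) (ochre / grey / all alike)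
* final G, as a percentage of the X charged, in ochre
* final G, as a percentage of the X charged, in grey

- percent here means X units held: one X.G counts as two
- constants are those at 25 °C; use the activation energies and enthalpies for any other temperature
- in a conversion E counts as not yet reacted

Let S be the pool X + E, K the constant of X ⇌ E, and m, j and c the constants of X → G, E → J and X + G → X.G. In ochre, X ⇌ E relaxes with a half-life of 0.244 min, far below the 50 min of the run, so this pre-equilibrium holds X at a steady share of S. Define the exposure τ as the time integral of [X]. Per unit of τ, G gains m and loses c[G], so it climbs towards the ceiling G* = m/c = 0.00353 M, the concentration at which capture equals making, and the fraction of the gap left is exp(−cτ).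

Counting X units, with each X.G as two, gives Bτ = Δ + G, where Δ is the pool consumed and B = 2m + jK, which is 0.0421 min⁻¹ in ochre. With capture near m, S falls first-order at B times the X share of the pool. Ochre then keeps 34.9 % of its pool, and one pass of G back into Δ gives 0.00330 M, or 6.60 % of the charge.

Grey differs from ochre in temperature. The rise that multiplies K by ρ = 1.55 multiplies each constant by ρ^(Ea/ΔH). So m becomes 0.193 min⁻¹, B becomes 0.843 min⁻¹, and G* becomes 0.00929 M. The reckoned pool half-life in grey is 2.10 min, far below 50 min, so Δ is taken as the charge and the same pass gives 0.00699 M, or 14.0 %. By this reckoning ochre ends 6.59 % short of a low ceiling, while grey ends 24.8 % short of a higher one, and grey still holds more G.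

The forecast names grey, with 6.5 % in ochre and 14.2 % in grey, slightly apart from the figures above, on the ground that “G is capped by the balance between its formation and its capture by X”.

The simulation puts more G in grey, with 6.56 % in ochre and 14.1 % in grey. At 500 min, ochre reads 6.94 % and grey 14.1 %. Those readings stand at 98.3 % of G* in ochre and 76.1 % of G* in grey.

The neighbour of ochre charged with 0.020 M of X has the same G*, now 17.6 % of its charge, and the same reckoned pool fraction, so the pass gives 0.00242 M, or 12.1 %. The simulated neighbour ends at 11.7 %.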